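**Plan**

- Retrosynthesis: the C8–CH2 bond to the acylphloroglucinol is cut first (an o-quinone methide from a Mannich base adding to the free C8 of ring A). Then O1–C2 and C3–C4 of ring C are cut together as one [4+2] operation. Last come the formyl carbon (the future C4), the prenyl group and the protecting groups, back to phloroglucinol.
- Enabling feature: ring C (O1, C2, C3, C4, C4a, C8a) has its two disconnected bonds, O1–C2 and C3–C4, on either side of a C2–C3 unit that is simply styrene. C4 traces back to the formyl carbon of a ring A salicylaldehyde whose only free hydroxyl becomes O1.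
- Forward order: ring A is dressed first (MOM, TIPS, prenyl at the future C6, formyl), ring C is closed, C4 is raised from methyl ether to ketone, the MOM groups are removed and the C8 benzyl arm is attached last.
- Stereochemistry: C2 (S) is the only stereocentre of the target and is set in the [4+2] step by a chiral phosphate counter-ion. C4 is created in the same step and erased on oxidation; basic media are avoided once the C4 ketone exists.

Key step: step 6

Assumption: the phosphoric acid enantiomer can be chosen to favour the 2S series; the sense of induction cannot be read from precedent and is to be confirmed on the first batch by correlating the deprotected flavanone with the natural 2S series.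

**Route**

Step 1
Reactants: 1 phloroglucinol (benzene-1,3,5-triol)
Product: 2 3,5-bis(methoxymethoxy)phenol
Conditions: MOMCl (2.1 equiv), i-Pr2NEt, DMF, 0 °C to rt; chromatography
Reagents that add atoms: chloromethyl methyl ether, COCCl
Why: O-alkylation of the phenol with an α-chloro ether (MOM protection); with two equivalents the bis-ether should be the main component of a statistical mixture and is separable from the mono- and tris-ethers.

Step 2
Reactants: 2 3,5-bis(methoxymethoxy)phenol
Product: 3 [3,5-bis(methoxymethoxy)phenoxy]tri(propan-2-yl)silane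
Conditions: TIPSCl, imidazole, DMF, rt
Reagents that add atoms: chlorotri(propan-2-yl)silane, CC(C)[Si](Cl)(C(C)C)C(C)C
Why: imidazole-promoted silylation of a phenol; the bulky TIPS ether should neither direct lithiation nor migrate to carbon in the next step.

Step 3
Reactants: 3 [3,5-bis(methoxymethoxy)phenoxy]tri(propan-2-yl)silane; 4 1-bromo-3-methylbut-2-ene (prenyl bromide)
Product: 6 [3,5-bis(methoxymethoxy)-4-(3-methylbut-2-enyl)phenoxy]tri(propan-2-yl)silane, via aryllithium 5 (not isolated)
Conditions: n-BuLi, THF, 0 °C; then 4, −78 °C to rt
Reagents that add atoms: 1-bromo-3-methylbut-2-ene (compound 4), CC(C)=CCBr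
Why: directed ortho-metalation, in which the C–H between the two MOM ethers is the only one flanked by two chelating groups, followed by SN2 displacement of the primary allylic bromide by the aryllithium.

Step 4
Reactants: 6 [3,5-bis(methoxymethoxy)-4-(3-methylbut-2-enyl)phenoxy]tri(propan-2-yl)silane
Product: 7 3,5-bis(methoxymethoxy)-4-(3-methylbut-2-enyl)phenol
Conditions: n-Bu4NF, AcOH, THF, 0 °C
Reagents that add atoms: none
Why: fluoride cleavage of an aryl silyl ether, buffered with acetic acid; MOM acetals and the alkene are inert to fluoride.

Step 5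
Reactants: 7 3,5-bis(methoxymethoxy)-4-(3-methylbut-2-enyl)phenol
Product: 8 2-hydroxy-4,6-bis(methoxymethoxy)-5-(3-methylbut-2-enyl)benzaldehyde
Conditions: MgCl2, Et3N, (CH2O)n, MeCN, reflux; aq. NH4Cl work-up
Reagents that add atoms: paraformaldehyde (reacting as formaldehyde), C=O
Why: Casnati–Skattebøl ortho-formylation, in which the magnesium phenoxide delivers formaldehyde to the ortho carbon and a second formaldehyde oxidises the hydroxymethyl intermediate by hydride transfer; the two ortho positions are equivalent, so a single salicylaldehyde should result.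

Step 6
Reactants: 8 2-hydroxy-4,6-bis(methoxymethoxy)-5-(3-methylbut-2-enyl)benzaldehyde; 9 trimethyl orthoformate; 10 styrene
Product: 13 (2S,4S)-4-methoxy-5,7-bis(methoxymethoxy)-6-(3-methylbut-2-enyl)-2-phenylchromane (2,4-cis flavan), via dimethyl acetal 11 (not isolated), via methoxy o-quinone methide 12 (not isolated)
Conditions: 3,3'-bis(2,4,6-triisopropylphenyl)-1,1'-binaphthyl-2,2'-diyl hydrogen phosphate (10 mol %, the appropriate enantiomer for the 2S product), 9 (2 equiv), 10 (20 equiv), 5 Å molecular sieves, toluene (0.02 M in 8), −20 °C to 0 °C; Et3N quench; chromatography on Et3N-deactivated silica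
Reagents that add atoms: trimethyl orthoformate (compound 9), COC(OC)OC; styrene (compound 10), C=Cc1ccccc1
Why: Proposed new method: the chiral acid should convert 8 and 9 into acetal 11 and, by loss of methanol, into the O-protonated form of 12, an aryl-stabilised oxocarbenium ion held by the phosphate through ion pairing and a hydrogen bond to the single ortho hydroxyl; the CH2 terminus of styrene then adds to the carboxonium carbon (C3–C4) and the phenol oxygen closes on the developing benzylic cation (O1–C2), an asynchronous inverse-demand hetero-Diels–Alder reaction. The closest known reactions are the Lewis acid (for example Sc(OTf)3) three-component coupling of salicylaldehydes, orthoformates and styrenes to 2,4-cis-4-alkoxy-2-arylchromans and chiral phosphoric acid [4+2] cycloadditions of o-quinone methides with vinylarenes, so only their combination is untested. Ring C is closed in the intermolecular [4+2] event itself, the second bond (O1–C2) forming as a six-membered closure of the phenol oxygen onto the benzylic carbon. The face of the carboxonium carbon that styrene attacks, and hence C4, is chosen by the binaphthyl pocket of the phosphate, and C2 follows from C4 through the endo transition state (phenyl under the heterodiene, E-configured methoxymethylidene), which gives the 2,4-cis flavan with 2S. Regiochemistry needs no control, because only one hydroxyl flanks the formyl group and the phenyl group must sit on the cation-stabilising C2, while chemoselectivity against the prenyl alkene rests on the large excess of styrene, the high dilution of 8 and the capping of both oxygens next to the prenyl group. The minor 2,4-trans isomer, which carries the opposite C2 configuration, is to be removed at this stage, and the acid is quenched at full conversion so that the labile C4 ether does not re-ionise and blur that relationship.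

Step 7
Reactants: 13 (2S,4S)-4-methoxy-5,7-bis(methoxymethoxy)-6-(3-methylbut-2-enyl)-2-phenylchromane
Product: 14 (2S)-5,7-bis(methoxymethoxy)-6-(3-methylbut-2-enyl)-2-phenylchroman-4-ol (both C4 epimers, used crude)
Conditions: pyridinium p-toluenesulfonate (20 mol %), THF/H2O, 0.01 M, rt
Reagents that add atoms: water, O
Why: acid-catalysed SN1 solvolysis of a benzylic ether, whose C4 cation is stabilised by O1 and the C5 and C7 oxygens and should therefore form under a pyridinium acid that leaves aryl MOM acetals intact; water in large excess at high dilution captures it, C2 is not involved and the C4 configuration is irrelevant.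

Step 8
Reactants: 14 (2S)-5,7-bis(methoxymethoxy)-6-(3-methylbut-2-enyl)-2-phenylchroman-4-ol
Product: 15 (2S)-5,7-bis(methoxymethoxy)-6-(3-methylbut-2-enyl)-2-phenylchroman-4-one
Conditions: (n-Pr)4N[RuO4] (5 mol %), N-methylmorpholine N-oxide, 4 Å molecular sieves, CH2Cl2, 0 °C to rt
Reagents that add atoms: none
Why: Ley–Griffith oxidation of a secondary benzylic alcohol under nearly neutral conditions, which should spare the trisubstituted alkene and the acetals and is too weakly basic at room temperature to open ring C, so C2 is kept.

Step 9
Reactants: 15 (2S)-5,7-bis(methoxymethoxy)-6-(3-methylbut-2-enyl)-2-phenylchroman-4-one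
Product: 16 (2S)-5,7-dihydroxy-6-(3-methylbut-2-enyl)-2-phenylchroman-4-one (6-prenylpinocembrin)
Conditions: 3 M aq. HCl, MeOH, 40 °C
Reagents that add atoms: none
Why: acid-catalysed cleavage of the MOM acetals by transfer of the methoxymethyl group to methanol; dilute acid at mild temperature should neither cyclise the prenyl group onto a neighbouring phenol nor open ring C, which acid does far more slowly than base.

Step 10
Reactants: 17 1-(2,4,6-trihydroxy-3-methylphenyl)ethanone (2,4,6-trihydroxy-3-methylacetophenone)
Product: 18 1-[3-[(dimethylamino)methyl]-2,4,6-trihydroxy-5-methylphenyl]ethanone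
Conditions: 37% aq. CH2O, 40% aq. Me2NH, EtOH, 0 °C to rt
Reagents that add atoms: formaldehyde, C=O; dimethylamine, CNC
Why: phenol Mannich reaction at the only unsubstituted ring carbon of the acylphloroglucinol.

Step 11
Reactants: 16 (2S)-5,7-dihydroxy-6-(3-methylbut-2-enyl)-2-phenylchroman-4-one; 18 1-[3-[(dimethylamino)methyl]-2,4,6-trihydroxy-5-methylphenyl]ethanone
Product: 20 (2S)-8-[(3-acetyl-2,4,6-trihydroxy-5-methylphenyl)methyl]-5,7-dihydroxy-6-(3-methylbut-2-enyl)-2-phenylchroman-4-one (the target), via o-quinone methide 19 (not isolated)
Conditions: 18 (1.3 equiv), 1,4-dioxane, 80 °C, slow N2 sweep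
Reagents that add atoms: none
Why: thermal loss of dimethylamine from the ortho-hydroxybenzylamine gives o-quinone methide 19, which is captured by C8, the only free carbon of ring A, in a Friedel–Crafts-type conjugate addition followed by rearomatisation; 18 has no free ring carbon and cannot couple with itself, and the volatile amine is swept out so that C2 is not exposed to base.

**Compound list**

1 | phloroglucinol (benzene-1,3,5-triol) | Oc1cc(O)cc(O)c1 | starting material
2 | 3,5-bis(methoxymethoxy)phenol | COCOc1cc(O)cc(OCOC)c1 | intermediate
3 | [3,5-bis(methoxymethoxy)phenoxy]tri(propan-2-yl)silane | COCOc1cc(OCOC)cc(O[Si](C(C)C)(C(C)C)C(C)C)c1 | intermediate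
4 | 1-bromo-3-methylbut-2-ene | CC(C)=CCBr | starting material
5 | [2,6-bis(methoxymethoxy)-4-(triisopropylsilyloxy)phenyl]lithium (formed in the flask) | [Li]c1c(OCOC)cc(O[Si](C(C)C)(C(C)C)C(C)C)cc1OCOC | intermediate
6 | [3,5-bis(methoxymethoxy)-4-(3-methylbut-2-enyl)phenoxy]tri(propan-2-yl)silane | CC(C)=CCc1c(OCOC)cc(O[Si](C(C)C)(C(C)C)C(C)C)cc1OCOC | intermediate
7 | 3,5-bis(methoxymethoxy)-4-(3-methylbut-2-enyl)phenol | CC(C)=CCc1c(OCOC)cc(O)cc1OCOC | intermediate
8 | 2-hydroxy-4,6-bis(methoxymethoxy)-5-(3-methylbut-2-enyl)benzaldehyde | O=Cc1c(O)cc(OCOC)c(CC=C(C)C)c1OCOC | intermediate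
9 | trimethyl orthoformate | COC(OC)OC | starting material
10 | styrene | C=Cc1ccccc1 | starting material
11 | 2-(dimethoxymethyl)-3,5-bis(methoxymethoxy)-4-(3-methylbut-2-enyl)phenol (formed in the flask) | COC(OC)c1c(O)cc(OCOC)c(CC=C(C)C)c1OCOC | intermediate
12 | (6E)-6-(methoxymethylidene)-3,5-bis(methoxymethoxy)-4-(3-methylbut-2-enyl)cyclohexa-2,4-dien-1-one (formed in the flask, reacts as its O-protonated phosphate ion pair) | CO/C=C1/C(=O)C=C(OCOC)C(CC=C(C)C)=C1OCOC | intermediate
13 | (2S,4S)-4-methoxy-5,7-bis(methoxymethoxy)-6-(3-methylbut-2-enyl)-2-phenylchromane | COCOc1c(CC=C(C)C)c(OCOC)c2c(c1)O[C@H](c1ccccc1)C[C@@H]2OC | intermediate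
14 | (2S)-5,7-bis(methoxymethoxy)-6-(3-methylbut-2-enyl)-2-phenylchroman-4-ol (C4 epimers) | COCOc1c(CC=C(C)C)c(OCOC)c2c(c1)O[C@H](c1ccccc1)CC2O | intermediate
15 | (2S)-5,7-bis(methoxymethoxy)-6-(3-methylbut-2-enyl)-2-phenylchroman-4-one | COCOc1c(CC=C(C)C)c(OCOC)c2c(c1)O[C@H](c1ccccc1)CC2=O | intermediate
16 | (2S)-5,7-dihydroxy-6-(3-methylbut-2-enyl)-2-phenylchroman-4-one | CC(C)=CCc1c(O)cc2O[C@H](c3ccccc3)CC(=O)c2c1O | intermediate
17 | 1-(2,4,6-trihydroxy-3-methylphenyl)ethanone | CC(=O)c1c(O)cc(O)c(C)c1O | starting material
18 | 1-[3-[(dimethylamino)methyl]-2,4,6-trihydroxy-5-methylphenyl]ethanone | CC(=O)c1c(O)c(C)c(O)c(CN(C)C)c1O | intermediate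
19 | 2-acetyl-3,5-dihydroxy-4-methyl-6-methylidenecyclohexa-2,4-dien-1-one (formed in the flask) | C=C1C(=O)C(C(C)=O)=C(O)C(C)=C1O | intermediate
20 | (2S)-8-[(3-acetyl-2,4,6-trihydroxy-5-methylphenyl)methyl]-5,7-dihydroxy-6-(3-methylbut-2-enyl)-2-phenylchroman-4-one | CC(=O)c1c(O)c(C)c(O)c(Cc2c(O)c(CC=C(C)C)c(O)c3c2O[C@H](c2ccccc2)CC3=O)c1O | target

**Step count**

Total: 11 steps. Longest linear sequence: 10 steps (steps 1 to 9 and step 11); step 10 prepares the side fragment.

**Steps most likely to fail**

1. Step 6. Styrene has no hydrogen-bonding handle, so enantiofacial discrimination inside the ion pair may be poor. The endo preference may also be incomplete, the product's C4 ether may re-ionise and add a second styrene, or a MOM acetal may exchange. Fallback, by known chemistry: starting again from 8, 9 and 10, the coupling is run with Sc(OTf)3 (5 mol %) in CH2Cl2 at rt, the established Lewis acid version. This gives racemic 2,4-cis-4-methoxy-5,7-bis(methoxymethoxy)-6-(3-methylbut-2-enyl)-2-phenylchromane F1. Hydrolysis as in step 7 gives racemic 5,7-bis(methoxymethoxy)-6-(3-methylbut-2-enyl)-2-phenylchroman-4-ol F2, and oxidation as in step 8 gives racemic 5,7-bis(methoxymethoxy)-6-(3-methylbut-2-enyl)-2-phenylchroman-4-one F3. Kinetic resolution by Noyori transfer hydrogenation with RuCl(p-cymene)[(R,R)-N-(p-toluenesulfonyl)-1,2-diphenylethylenediamine] and HCO2H/Et3N at rt, stopped near half conversion, is expected to reduce the (2R)-ketone to (2R,4R)-5,7-bis(methoxymethoxy)-6-(3-methylbut-2-enyl)-2-phenylchroman-4-ol F4, which is separated and set aside. The unreacted (2S)-ketone is 15, and the route resumes at step 9.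

2. Step 11. The dimethylamine released during the heated coupling may open ring C of the flavanone by retro-oxa-Michael reaction and erode the C2 configuration, or the quinone methide may be held up in reversible O-alkylation. Fallback: amine release and C–C bond formation are separated. Starting from 18, heating in methanol converts the Mannich base, by way of 19, into 1-[2,4,6-trihydroxy-3-(methoxymethyl)-5-methylphenyl]ethanone F5, the dimethylamine leaving with the solvent. F5 and 16 are then joined under acid catalysis (p-TsOH, 5 mol %, dioxane, 50 °C), which regenerates 19 by loss of methanol in a medium where ring C stays closed, and gives 20 directly.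

3. Step 7. The C4 cation may be intercepted by C8 of a second molecule (4-to-8 linked dimers), may lose a proton to the flav-3-ene, or the acid may begin to remove a MOM group. Fallback: oxidative instead of solvolytic unmasking. Starting from 13, 2,3-dichloro-5,6-dicyano-1,4-benzoquinone in CH2Cl2 over pH 7 phosphate buffer at 0 °C abstracts hydride from C4, the only C–H that is both benzylic to ring A and alpha to an ether oxygen. Water converts the resulting oxocarbenium ion into a hemiketal that loses methanol to give 15 in one operation. No new compound is isolated on the way (F0), and the route resumes at step 9.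

**Further compounds**

F1 | step 6 | racemic 2,4-cis-4-methoxy-5,7-bis(methoxymethoxy)-6-(3-methylbut-2-enyl)-2-phenylchromane (13 and its enantiomer in equal parts) | COCOc1c(CC=C(C)C)c(OCOC)c2c(c1)O[C@H](c1ccccc1)C[C@@H]2OC.COCOc1c(CC=C(C)C)c(OCOC)c2c(c1)O[C@@H](c1ccccc1)C[C@H]2OC
F2 | step 6 | racemic 5,7-bis(methoxymethoxy)-6-(3-methylbut-2-enyl)-2-phenylchroman-4-ol (C4 epimers) | COCOc1c(CC=C(C)C)c(OCOC)c2c(c1)OC(c1ccccc1)CC2O
F3 | step 6 | racemic 5,7-bis(methoxymethoxy)-6-(3-methylbut-2-enyl)-2-phenylchroman-4-one | COCOc1c(CC=C(C)C)c(OCOC)c2c(c1)OC(c1ccccc1)CC2=O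
F4 | step 6 | (2R,4R)-5,7-bis(methoxymethoxy)-6-(3-methylbut-2-enyl)-2-phenylchroman-4-ol | COCOc1c(CC=C(C)C)c(OCOC)c2c(c1)O[C@@H](c1ccccc1)C[C@H]2O
F5 | step 11 | 1-[2,4,6-trihydroxy-3-(methoxymethyl)-5-methylphenyl]ethanone | CC(=O)c1c(O)c(C)c(O)c(COC)c1O
F0 | step 7 | none | none
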